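The blue run is slow: at its last reading, 6.00 min, it holds 14.4% of target and 85.7% of electrophile, and the flask in question runs ten times that span.

in all of them: electrophile 0.10 M
- blue: nucleophile 0.10 M; buffer base 0.10 M; buffer acid 0.0050 M; protic impurity 5 mM; run made earlier
- flask: nucleophile 0.100 M; buffer base 0.100 M; buffer acid 0.0100 M; protic impurity 5.00 mM; time 1.0 h

- blue (time / min: electrophile / %, target / %): 0.333: 99.0, 1.9; 1.00: 98.8, 2.5; 1.50: 95.0, 4.2; 2.50: 93.0, 7.4; 4.00: 89.1, 9.6; 5.00: 88.2, 12.0; 6.00: 85.7, 14.4

(scatter of a reading: 1 percentage point)

- the earlier runs do not show the pH; that part of a forecast is a guess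

- part of the electrophile that has reacted at 1.0 h
- pH of the solution at 1.0 h

The flask looks nearly the same as the blue run, since among the charges the buffer acid differs, by 0.00500 M. To price that difference, one nucleophile is followed to its first fork: on this reckoning's assumption, a buffer acid or a protic impurity may take it before any electrophile does, one for one. The working nucleophile, the nucleophile charged less the buffer acid and protic impurity charged, comes to 0.0850 M in the flask and 0.0900 M in the blue run. If the early pace goes with it, the flask moves at 0.944 of the blue pace, which turns the last blue target reading into 13.6% at the same minute. This reckoning therefore expects the two flasks to stay close up to the hour, with the electrophile used in the flask under 85.0%, the working nucleophile per electrophile charged. How far under, the readings do not say, and they show no pH.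

The forecast gives 60% and pH 8, and where this reckoning takes the buffer acid as a small change of pace, the forecast holds a larger one open: “If the rate follows base/acid, it could halve”.

    electrophile + nucleophile → acid + target + leaving group (k = 0.00570 M⁻¹ s⁻¹)
    protonated nucleophile ⇌ nucleophile + acid, settled at all times (K = 1.60 × 10⁻⁷ M)
    buffer acid ⇌ buffer base + acid, settled at all times (K = 1.60 × 10⁻⁶ M)
    nucleophile + protic impurity → quenched reagent (k = 0.0340 M⁻¹ s⁻¹)
    target + leaving group → side product (k = 0.00230 M⁻¹ s⁻¹)
    2 nucleophile → self-condensation product (k = 0.00400 M⁻¹ s⁻¹)

The flask gives 38.2% at pH 6.34, and the blue run carried to the same hour gives 38.7%. At that hour the nucleophile, the limiting reagent here, has 8.1% of its charge still free, less than the 62% of the electrophile, and 0.0235 M more stands as protonated nucleophile. Of the flask's working nucleophile, 0.0850 M, the electrophile has taken 0.0382 M, a share of 44.9%. The neighbour flask with 0.40 M of nucleophile has 0.385 M working and reaches 73.4%, so its electrophile has taken 0.0734 M, a share of 19.1%.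

The earlier runs and the new flask stem from a simulated flask for an exercise; the scatter is artificial.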